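## Retrosynthetic overview

1. Glaucolide L ⇐ Stille hydroxymethylation at C11 (C11–C13 bond) and methacrylation of O8 of an 11-iodo macrocyclic butenolide.
2. Ten-membered carbocycle (formed last) ⇐ intramolecular Nozaki–Hiyama–Kishi closure of C7–C8 between the β-iodide of a 3,4-diiodobutenolide and a C8 aldehyde.
3. Butenolide (formed second) ⇐ syn-distannation and lactonisation of a γ-hydroxy ynoate; C6 comes from a catalytic asymmetric alkynylation of an E-enal with methyl propiolate.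
4. Epoxide (formed first) ⇐ hydroxyl-directed epoxidation of the E C4=C5 alkene by the free C6 alcohol (threo).
5. C1/C10 syn pair ⇐ catalytic asymmetric Z-crotylboration of the aldehyde from selective ozonolysis of geranyl acetate; the crotyl vinyl group later becomes the C8 aldehyde.

Position labels follow germacrane numbering: C1 = CH–OAc, C4/C5 = epoxide, C6 = lactone CH–O, C7=C11 = butenolide alkene, C8 = CH–O-methacrylate, C10 = CH–CH3, C12 = lactone C=O, C13 = CH2OH.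

Assumption: for (R)-TRIP and (S,S)-ProPhenol the enantiomer named is the one taken to give the drawn configuration; if the sense of induction on these substrates is the opposite, the mirror-image catalyst is meant.

## Route

Step 1
Reactants: 1 geranyl acetate [(2E)-3,7-dimethylocta-2,6-dien-1-yl acetate]
Product: 3 (2E)-3-methyl-6-oxohex-2-en-1-yl acetate, via ozonide 2 (not isolated)
Conditions: O3 (1.0 equiv), CH2Cl2, −78 °C; then Me2S, −78 °C to rt
Reagents that add atoms: ozone [O-][O+]=O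
Why: Chemoselective ozonolysis of the electron-rich isopropylidene alkene, the other trisubstituted alkene being deactivated by its allylic acetoxy group and keeping its E geometry; no stereocentre is formed.

Step 2
Reactants: 3 (2E)-3-methyl-6-oxohex-2-en-1-yl acetate; 4 cis-crotylboronic acid pinacol ester [2-[(2Z)-but-2-en-1-yl]-4,4,5,5-tetramethyl-1,3,2-dioxaborolane]
Product: 7 (2E,6S,7S)-3,7-dimethylnona-2,8-diene-1,6-diol, via boronate ester 5 (not isolated), via hydroxy acetate 6 (not isolated)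
Conditions: (R)-TRIP (5 mol%), toluene, −30 °C; then K2CO3 (cat.), MeOH, rt
Reagents that add atoms: none
Why: Chiral phosphoric acid catalysed crotylboration through a closed chair transition state, in which the Z-crotyl geometry gives the syn C1–OH/C10–CH3 pair and the catalyst directs attack to the Re face of the aldehyde (1S,10S), followed by methanolysis of the boronate and of the allylic acetate.

Step 3
Reactants: 7 (2E,6S,7S)-3,7-dimethylnona-2,8-diene-1,6-diol
Product: 8 (2E,6S,7S)-6-hydroxy-3,7-dimethylnona-2,8-dienal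
Conditions: MnO2 (15 equiv), CH2Cl2, rt
Reagents that add atoms: none
Why: MnO2 oxidises only the primary allylic alcohol to the E-enal and leaves the secondary homoallylic alcohol and both stereocentres untouched (chemoselective allylic oxidation).

Step 4
Reactants: 8 (2E,6S,7S)-6-hydroxy-3,7-dimethylnona-2,8-dienal
Product: 9 (3S,4S,7E)-3,7-dimethyl-9-oxonona-1,7-dien-4-yl acetate
Conditions: Ac2O, pyridine, DMAP (cat.), CH2Cl2, 0 °C
Reagents that add atoms: acetic anhydride CC(=O)OC(C)=O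
Why: DMAP-catalysed O-acylation installs the C1 acetate of the target with retention at C1.

Step 5
Reactants: 9 (3S,4S,7E)-3,7-dimethyl-9-oxonona-1,7-dien-4-yl acetate; 10 methyl propiolate
Product: 12 methyl (4R,5E,9S,10S)-9-acetoxy-4-hydroxy-6,10-dimethyldodeca-5,11-dien-2-ynoate, via methylzinc acetylide 11 (not isolated)
Conditions: Me2Zn (3 equiv), (S,S)-ProPhenol (20 mol%), Ph3P=O (40 mol%), toluene, 4 °C
Reagents that add atoms: none
Why: Me2Zn/ProPhenol-mediated catalytic asymmetric alkynylation adds the zinc acetylide 1,2 to the Si face of the enal and so sets C6 (4R in 12) under catalyst control, the remote C1/C10 centres not interfering.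

Step 6
Reactants: 12 methyl (4R,5E,9S,10S)-9-acetoxy-4-hydroxy-6,10-dimethyldodeca-5,11-dien-2-ynoate
Product: 13 methyl (4S)-4-[(2R,3R)-3-[(3S,4S)-3-acetoxy-4-methylhex-5-en-1-yl]-3-methyloxiran-2-yl]-4-hydroxybut-2-ynoate
Conditions: mCPBA (1.1 equiv), NaHCO3, CH2Cl2, 0 °C
Reagents that add atoms: mCPBA OOC(=O)c1cccc(Cl)c1
Why: Hydroxyl-directed (Henbest) peracid epoxidation of the only trisubstituted alkene, in which A(1,3) strain with the cis C4-methyl keeps the carbinol hydrogen in the alkene plane so that oxygen is delivered syn to the hydroxyl, giving the threo 4R,5R,6S epoxy alcohol while the terminal vinyl group and the ynoate stay intact.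

Step 7
Reactants: 13 methyl (4S)-4-[(2R,3R)-3-[(3S,4S)-3-acetoxy-4-methylhex-5-en-1-yl]-3-methyloxiran-2-yl]-4-hydroxybut-2-ynoate
Product: 15 (3S,4S)-4-methyl-1-[(2R,3R)-2-methyl-3-[(2R)-5-oxo-3,4-bis(trimethylstannyl)-2,5-dihydrofuran-2-yl]oxiran-2-yl]hex-5-en-3-yl acetate, via open-chain distannyl hydroxy ester 14 (not isolated)
Conditions: (Me3Sn)2 (1.2 equiv), Pd(PPh3)4 (5 mol%), THF, rt to 50 °C
Reagents that add atoms: hexamethylditin C[Sn](C)(C)[Sn](C)(C)C
Why: Palladium-catalysed syn-distannation of the ynoate puts the C6 carbinol cis to the ester, so the Z-γ-hydroxy enoate lactonises at once to the butenolide with C6 unchanged and a tin handle on each alkene carbon.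

Step 8
Reactants: 15 (3S,4S)-4-methyl-1-[(2R,3R)-2-methyl-3-[(2R)-5-oxo-3,4-bis(trimethylstannyl)-2,5-dihydrofuran-2-yl]oxiran-2-yl]hex-5-en-3-yl acetate
Product: 17 (3S,4S)-6-hydroxy-4-methyl-1-[(2R,3R)-2-methyl-3-[(2R)-5-oxo-3,4-bis(trimethylstannyl)-2,5-dihydrofuran-2-yl]oxiran-2-yl]hexan-3-yl acetate, via alkylborane 16 (not isolated)
Conditions: 9-BBN (2 equiv), THF, 0 °C to rt; then 30% H2O2, pH 7 phosphate buffer, 0 °C
Reagents that add atoms: hydrogen peroxide OO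
Why: Anti-Markovnikov hydroboration–oxidation with the bulky borane touches only the monosubstituted alkene and turns it into the C8 primary alcohol without affecting the tetrasubstituted stannyl alkene, epoxide, lactone or acetate.

Step 9
Reactants: 17 (3S,4S)-6-hydroxy-4-methyl-1-[(2R,3R)-2-methyl-3-[(2R)-5-oxo-3,4-bis(trimethylstannyl)-2,5-dihydrofuran-2-yl]oxiran-2-yl]hexan-3-yl acetate
Product: 18 (3S,4S)-4-methyl-1-[(2R,3R)-2-methyl-3-[(2R)-5-oxo-3,4-bis(trimethylstannyl)-2,5-dihydrofuran-2-yl]oxiran-2-yl]-6-oxohexan-3-yl acetate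
Conditions: Dess–Martin periodinane, NaHCO3, CH2Cl2, rt
Reagents that add atoms: none
Why: Buffered Dess–Martin oxidation converts the primary alcohol into the C8 aldehyde under neutral conditions that spare the stannanes and the epoxide.

Step 10
Reactants: 18 (3S,4S)-4-methyl-1-[(2R,3R)-2-methyl-3-[(2R)-5-oxo-3,4-bis(trimethylstannyl)-2,5-dihydrofuran-2-yl]oxiran-2-yl]-6-oxohexan-3-yl acetate
Product: 20 (3S,4S)-1-[(2R,3R)-3-[(2R)-3,4-diiodo-5-oxo-2,5-dihydrofuran-2-yl]-2-methyloxiran-2-yl]-4-methyl-6-oxohexan-3-yl acetate, via monoiodide 19 (not isolated)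
Conditions: I2 (2.2 equiv), CH2Cl2, 0 °C
Reagents that add atoms: iodine II
Why: Electrophilic ipso-iododestannylation replaces both alkenyl C–Sn bonds (the α one first) by C–I within the ring, giving the 3,4-diiodobutenolide without touching any stereocentre.

Step 11
Reactants: 20 (3S,4S)-1-[(2R,3R)-3-[(2R)-3,4-diiodo-5-oxo-2,5-dihydrofuran-2-yl]-2-methyloxiran-2-yl]-4-methyl-6-oxohexan-3-yl acetate
Product: 22 (1S,4R,5R,6S,8S,10S)-1-acetoxy-4,5-epoxy-8-hydroxy-11-iodo-13-norgermacr-7(11)-en-12,6-olide, via alkenylchromium dichloride 21 (not isolated)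
Conditions: CrCl2 (8 equiv), NiCl2 (2 mol%), DMSO/THF, rt, slow addition to 2 mM
Reagents that add atoms: none
Why: Intramolecular Nozaki–Hiyama–Kishi reaction, in which zerovalent nickel inserts preferentially into the β C–I bond (a vinylogous acyl iodide), transmetalation to chromium and 1,2-addition to the aldehyde close the ten-membered ring, and the C8 carbinol (8S) is set by substrate control in the macrocyclic transition state.

Step 12
Reactants: 22 (1S,4R,5R,6S,8S,10S)-1-acetoxy-4,5-epoxy-8-hydroxy-11-iodo-13-norgermacr-7(11)-en-12,6-olide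
Product: 23 (1S,4R,5R,6S,8S,10S)-1-acetoxy-4,5-epoxy-11-iodo-8-(methacryloyloxy)-13-norgermacr-7(11)-en-12,6-olide
Conditions: methacrylic anhydride (3 equiv), Et3N, DMAP, CH2Cl2, 0 °C to rt
Reagents that add atoms: methacrylic anhydride C=C(C)C(=O)OC(=O)C(C)=C
Why: DMAP-catalysed acylation of the secondary allylic alcohol gives the C8 methacrylate with retention at C8.

Step 13
Reactants: 23 (1S,4R,5R,6S,8S,10S)-1-acetoxy-4,5-epoxy-11-iodo-8-(methacryloyloxy)-13-norgermacr-7(11)-en-12,6-olide; 24 (tributylstannyl)methanol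
Product: 25 glaucolide L [(1S,4R,5R,6S,8S,10S)-1-acetoxy-4,5-epoxy-13-hydroxy-8-(methacryloyloxy)germacr-7(11)-en-12,6-olide]
Conditions: Pd(PPh3)4 (10 mol%), CuI (20 mol%), dioxane, 60 °C
Reagents that add atoms: none
Why: Stille cross-coupling of the α-iodobutenolide transfers the hydroxymethyl group to C11 under neutral conditions, so no protecting group is needed and no stereocentre is touched.

## Compound list

1 | geranyl acetate [(2E)-3,7-dimethylocta-2,6-dien-1-yl acetate] | CC(C)=CCC/C(C)=C/COC(C)=O | starting material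
2 | (2E)-5-(5,5-dimethyl-1,2,4-trioxolan-3-yl)-3-methylpent-2-en-1-yl acetate (ozonide) | CC1(C)OOC(CC/C(C)=C/COC(C)=O)O1 | intermediate
3 | (2E)-3-methyl-6-oxohex-2-en-1-yl acetate | O=CCC/C(C)=C/COC(C)=O | intermediate
4 | cis-crotylboronic acid pinacol ester [2-[(2Z)-but-2-en-1-yl]-4,4,5,5-tetramethyl-1,3,2-dioxaborolane] | C/C=C\CB1OC(C)(C)C(C)(C)O1 | starting material
5 | (2E,6S,7S)-3,7-dimethyl-6-[(4,4,5,5-tetramethyl-1,3,2-dioxaborolan-2-yl)oxy]nona-2,8-dien-1-yl acetate | C=C[C@H](C)[C@@H](OB1OC(C)(C)C(C)(C)O1)CC/C(C)=C/COC(C)=O | intermediate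
6 | (2E,6S,7S)-6-hydroxy-3,7-dimethylnona-2,8-dien-1-yl acetate | C=C[C@H](C)[C@@H](O)CC/C(C)=C/COC(C)=O | intermediate
7 | (2E,6S,7S)-3,7-dimethylnona-2,8-diene-1,6-diol | C=C[C@H](C)[C@@H](O)CC/C(C)=C/CO | intermediate
8 | (2E,6S,7S)-6-hydroxy-3,7-dimethylnona-2,8-dienal | C=C[C@H](C)[C@@H](O)CC/C(C)=C/C=O | intermediate
9 | (3S,4S,7E)-3,7-dimethyl-9-oxonona-1,7-dien-4-yl acetate | C=C[C@H](C)[C@@H](OC(C)=O)CC/C(C)=C/C=O | intermediate
10 | methyl propiolate | C#CC(=O)OC | starting material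
11 | methyl 3-(methylzincio)prop-2-ynoate (methylzinc acetylide) | C[Zn]C#CC(=O)OC | intermediate
12 | methyl (4R,5E,9S,10S)-9-acetoxy-4-hydroxy-6,10-dimethyldodeca-5,11-dien-2-ynoate | C=C[C@H](C)[C@@H](OC(C)=O)CC/C(C)=C/[C@@H](O)C#CC(=O)OC | intermediate
13 | methyl (4S)-4-[(2R,3R)-3-[(3S,4S)-3-acetoxy-4-methylhex-5-en-1-yl]-3-methyloxiran-2-yl]-4-hydroxybut-2-ynoate | C=C[C@H](C)[C@@H](OC(C)=O)CC[C@@]1(C)O[C@@H]1[C@@H](O)C#CC(=O)OC | intermediate
14 | methyl (2Z,4R)-4-[(2R,3R)-3-[(3S,4S)-3-acetoxy-4-methylhex-5-en-1-yl]-3-methyloxiran-2-yl]-4-hydroxy-2,3-bis(trimethylstannyl)but-2-enoate | C=C[C@H](C)[C@@H](OC(C)=O)CC[C@@]1(C)O[C@@H]1[C@@H](O)/C([Sn](C)(C)C)=C(/[Sn](C)(C)C)C(=O)OC | intermediate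
15 | (3S,4S)-4-methyl-1-[(2R,3R)-2-methyl-3-[(2R)-5-oxo-3,4-bis(trimethylstannyl)-2,5-dihydrofuran-2-yl]oxiran-2-yl]hex-5-en-3-yl acetate | C=C[C@H](C)[C@@H](OC(C)=O)CC[C@@]1(C)O[C@@H]1[C@H]2OC(=O)C([Sn](C)(C)C)=C2[Sn](C)(C)C | intermediate
16 | (3S,4S)-6-(9-borabicyclo[3.3.1]nonan-9-yl)-4-methyl-1-[(2R,3R)-2-methyl-3-[(2R)-5-oxo-3,4-bis(trimethylstannyl)-2,5-dihydrofuran-2-yl]oxiran-2-yl]hexan-3-yl acetate | B1(C2CCCC1CCC2)CC[C@H](C)[C@@H](OC(C)=O)CC[C@@]3(C)O[C@@H]3[C@H]4OC(=O)C([Sn](C)(C)C)=C4[Sn](C)(C)C | intermediate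
17 | (3S,4S)-6-hydroxy-4-methyl-1-[(2R,3R)-2-methyl-3-[(2R)-5-oxo-3,4-bis(trimethylstannyl)-2,5-dihydrofuran-2-yl]oxiran-2-yl]hexan-3-yl acetate | OCC[C@H](C)[C@@H](OC(C)=O)CC[C@@]1(C)O[C@@H]1[C@H]2OC(=O)C([Sn](C)(C)C)=C2[Sn](C)(C)C | intermediate
18 | (3S,4S)-4-methyl-1-[(2R,3R)-2-methyl-3-[(2R)-5-oxo-3,4-bis(trimethylstannyl)-2,5-dihydrofuran-2-yl]oxiran-2-yl]-6-oxohexan-3-yl acetate | O=CC[C@H](C)[C@@H](OC(C)=O)CC[C@@]1(C)O[C@@H]1[C@H]2OC(=O)C([Sn](C)(C)C)=C2[Sn](C)(C)C | intermediate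
19 | (3S,4S)-1-[(2R,3R)-3-[(2R)-4-iodo-5-oxo-3-(trimethylstannyl)-2,5-dihydrofuran-2-yl]-2-methyloxiran-2-yl]-4-methyl-6-oxohexan-3-yl acetate | O=CC[C@H](C)[C@@H](OC(C)=O)CC[C@@]1(C)O[C@@H]1[C@H]2OC(=O)C(I)=C2[Sn](C)(C)C | intermediate
20 | (3S,4S)-1-[(2R,3R)-3-[(2R)-3,4-diiodo-5-oxo-2,5-dihydrofuran-2-yl]-2-methyloxiran-2-yl]-4-methyl-6-oxohexan-3-yl acetate | O=CC[C@H](C)[C@@H](OC(C)=O)CC[C@@]1(C)O[C@@H]1[C@H]2OC(=O)C(I)=C2I | intermediate
21 | [(2R)-2-[(2R,3R)-3-[(3S,4S)-3-acetoxy-4-methyl-6-oxohexyl]-3-methyloxiran-2-yl]-4-iodo-5-oxo-2,5-dihydrofuran-3-yl]chromium dichloride | O=CC[C@H](C)[C@@H](OC(C)=O)CC[C@@]1(C)O[C@@H]1[C@H]2OC(=O)C(I)=C2[Cr](Cl)Cl | intermediate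
22 | (1S,4R,5R,6S,8S,10S)-1-acetoxy-4,5-epoxy-8-hydroxy-11-iodo-13-norgermacr-7(11)-en-12,6-olide | O[C@H]1C[C@H](C)[C@@H](OC(C)=O)CC[C@@]2(C)O[C@@H]2[C@H]2OC(=O)C(I)=C12 | intermediate
23 | (1S,4R,5R,6S,8S,10S)-1-acetoxy-4,5-epoxy-11-iodo-8-(methacryloyloxy)-13-norgermacr-7(11)-en-12,6-olide | C=C(C)C(=O)O[C@H]1C[C@H](C)[C@@H](OC(C)=O)CC[C@@]2(C)O[C@@H]2[C@H]2OC(=O)C(I)=C12 | intermediate
24 | (tributylstannyl)methanol | CCCC[Sn](CCCC)(CCCC)CO | starting material
25 | glaucolide L [(1S,4R,5R,6S,8S,10S)-1-acetoxy-4,5-epoxy-13-hydroxy-8-(methacryloyloxy)germacr-7(11)-en-12,6-olide] | C=C(C)C(=O)O[C@H]1C[C@H](C)[C@@H](OC(C)=O)CC[C@@]2(C)O[C@@H]2[C@H]2OC(=O)C(CO)=C12 | target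

## Step count and risks

Total step count: 13. Longest linear sequence: 13 steps from geranyl acetate 1; compounds 4, 10 and 24 are bought.

The three steps most likely to fail:

- **Step 6 (directed epoxidation).** The slim alkynyl group on the carbinol exerts little allylic strain, so the threo:erythro ratio may be low. Fallback: set out from 9 and 10 but run the alkynylation with (R,R)-ProPhenol to obtain methyl (4S,5E,9S,10S)-9-acetoxy-4-hydroxy-6,10-dimethyldodeca-5,11-dien-2-ynoate F1. Sharpless epoxidation in the matched sense (Ti(OiPr)4, D-(−)-diisopropyl tartrate, TBHP, 4 Å MS, CH2Cl2, −20 °C) is reliably erythro-selective and gives methyl (4R)-4-[(2R,3R)-3-[(3S,4S)-3-acetoxy-4-methylhex-5-en-1-yl]-3-methyloxiran-2-yl]-4-hydroxybut-2-ynoate F2 with the required 4R,5R epoxide. Mitsunobu reaction with 4-nitrobenzoic acid (PPh3, DIAD, toluene, 0 °C) inverts the carbinol to methyl (4S)-4-[(2R,3R)-3-[(3S,4S)-3-acetoxy-4-methylhex-5-en-1-yl]-3-methyloxiran-2-yl]-4-[(4-nitrobenzoyl)oxy]but-2-ynoate F3. Brief methanolysis (K2CO3 cat., MeOH, −10 °C; the activated ester goes before the acetate) comes back to the route at 13.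

- **Step 11 (ring closure).** The ten-membered ring may close slowly, the second iodide may be reduced, and the sense of induction at C8 is not predictable with confidence. Fallback for the stereochemical outcome: set out from 20; if the closure gives mainly the C8 epimer (1S,4R,5R,6S,8R,10S)-1-acetoxy-4,5-epoxy-8-hydroxy-11-iodo-13-norgermacr-7(11)-en-12,6-olide F4, esterify it with methacrylic acid under Mitsunobu conditions (PPh3, DIAD, toluene, 0 °C). This inverts C8, replaces step 12 and comes back to the route at 23.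

- **Step 13 (Stille hydroxymethylation).** A hindered tetrasubstituted α-iodobutenolide next to a methacrylate may couple sluggishly or lose iodine by reduction. Fallback: set out from 23; reductive carbonylation (CO 1 atm, Bu3SnH by syringe pump, Pd(PPh3)4, THF, 50 °C) gives the C13 aldehyde (1S,4R,5R,6S,8S,10S)-1-acetoxy-4,5-epoxy-8-(methacryloyloxy)-13-oxogermacr-7(11)-en-12,6-olide F5. Luche reduction (NaBH4, CeCl3·7H2O, MeOH, −78 °C) then reduces only the aldehyde and comes back to the route at 25.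

## Further compounds

F1 | step 6 | methyl (4S,5E,9S,10S)-9-acetoxy-4-hydroxy-6,10-dimethyldodeca-5,11-dien-2-ynoate | C=C[C@H](C)[C@@H](OC(C)=O)CC/C(C)=C/[C@H](O)C#CC(=O)OC
F2 | step 6 | methyl (4R)-4-[(2R,3R)-3-[(3S,4S)-3-acetoxy-4-methylhex-5-en-1-yl]-3-methyloxiran-2-yl]-4-hydroxybut-2-ynoate | C=C[C@H](C)[C@@H](OC(C)=O)CC[C@@]1(C)O[C@@H]1[C@H](O)C#CC(=O)OC
F3 | step 6 | methyl (4S)-4-[(2R,3R)-3-[(3S,4S)-3-acetoxy-4-methylhex-5-en-1-yl]-3-methyloxiran-2-yl]-4-[(4-nitrobenzoyl)oxy]but-2-ynoate | C=C[C@H](C)[C@@H](OC(C)=O)CC[C@@]1(C)O[C@@H]1[C@@H](OC(=O)c2ccc(cc2)[N+](=O)[O-])C#CC(=O)OC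
F4 | step 11 | (1S,4R,5R,6S,8R,10S)-1-acetoxy-4,5-epoxy-8-hydroxy-11-iodo-13-norgermacr-7(11)-en-12,6-olide | O[C@@H]1C[C@H](C)[C@@H](OC(C)=O)CC[C@@]2(C)O[C@@H]2[C@H]2OC(=O)C(I)=C12
F5 | step 13 | (1S,4R,5R,6S,8S,10S)-1-acetoxy-4,5-epoxy-8-(methacryloyloxy)-13-oxogermacr-7(11)-en-12,6-olide | C=C(C)C(=O)O[C@H]1C[C@H](C)[C@@H](OC(C)=O)CC[C@@]2(C)O[C@@H]2[C@H]2OC(=O)C(C=O)=C12
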